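**Plan**
- Cuts, last to first: (a) the bond from ring A carbon C1' to the cinnamoyl carbonyl; (b) C2–aryl and C3–O of the oxane, back to a C2=C3 enol ether; (c) the C4–ring A bond, back to an aryl cuprate and an ynoate; (d) the C5–C(alkyne) and CH2–CH2(benzyl) bonds, back to (S)-epichlorohydrin.
- Forward: epichlorohydrin → epoxide → hydroxy ynoate → cuprate addition with lactonisation (this closes the six-membered O-ring) → hydrogenation → lactol → glycal → epoxidation and aryl transfer → acetates → MOM removal → C-acylation of ring A → methanolysis.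
- Stereochemistry: C6 from (S)-epichlorohydrin; C4 by hydrogenation cis to the C6 chain; C3 by epoxidation trans to the C4 aryl group; C2 by aryl delivery from aluminium syn to the C3 oxygen (axial, trans to C6).
- Feature used by the key step: in 25, ring A is a 2-alkyl-5-methoxyresorcinol. Its two free ring carbons (each between an OH and the OMe, para to the other OH) are exchanged by rotation about the ring A–C4(oxane) bond, so acylation at either gives the same ketone; the ortho OH then chelates the new carbonyl and stops a second acylation.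
- Helpers: acetates make the C2 aryl ring electron-poor, so the benzylic C2–O1 bond should not ionise under Lewis acid; they are removed in the last step.

Key step: step 13

Assumption: 1, 3, 4, 8, 18 and 26 are bought, dimethyldioxirane is used as a prepared acetone solution, and Lewis acids that only activate (BF3·OEt2, ZnBr2) are taken as unchanged by their step.

Step 1
Reactants: 1 5-methoxybenzene-1,3-diol
Product: 2 1-methoxy-3,5-bis(methoxymethoxy)benzene
Conditions: NaH, MOMCl, DMF, 0 °C → rt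
Reagents that add atoms: chloromethyl methyl ether, COCCl
Why: Williamson-type O-alkylation of both phenoxides (MOM protection) gives the bis-acetal whose two oxygens later direct lithiation to the ring carbon between them.

Step 2
Reactants: 3 4-(benzyloxy)benzyl chloride; 4 (S)-epichlorohydrin
Product: 7 (S)-2-{2-[4-(benzyloxy)phenyl]ethyl}oxirane, via benzylic Grignard reagent 5 (not isolated), via chlorohydrin alkoxide 6 (not isolated)
Conditions: Mg, THF, 0 °C; 4, CuI (5 mol %), −40 → 0 °C; then aq. NaOH, rt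
Reagents that add atoms: none
Why: Copper-catalysed Grignard opening at the CH2 terminus of the epoxide followed by intramolecular Williamson closure of the chlorohydrin alkoxide leaves the carbinol carbon untouched, so the future C6 comes unchanged from the chiral pool.

Step 3
Reactants: 7 (S)-2-{2-[4-(benzyloxy)phenyl]ethyl}oxirane; 8 ethyl propiolate
Product: 10 ethyl (S)-7-[4-(benzyloxy)phenyl]-5-hydroxyhept-2-ynoate, via lithium acetylide 9 (not isolated)
Conditions: 8, n-BuLi, THF, −78 °C; BF3·OEt2, then 7, −78 °C; H2O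
Reagents that add atoms: none
Why: BF3-mediated alkynylation of a terminal epoxide (Yamaguchi–Hirao) attacks the CH2 carbon only, so the stereocenter is not involved.

Step 4
Reactants: 2 1-methoxy-3,5-bis(methoxymethoxy)benzene; 10 ethyl (S)-7-[4-(benzyloxy)phenyl]-5-hydroxyhept-2-ynoate
Product: 13 (6S)-6-{2-[4-(benzyloxy)phenyl]ethyl}-4-[4-methoxy-2,6-bis(methoxymethoxy)phenyl]-5,6-dihydro-2H-pyran-2-one, via aryllithium 11 (not isolated), via lithium diarylcuprate 12 (not isolated)
Conditions: 2 (2.2 equiv), n-BuLi, THF, 0 °C; CuBr·SMe2 (1.1 equiv), −40 °C; 10, −78 → −20 °C; AcOH, then rt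
Reagents that add atoms: none
Why: Directed ortho-lithiation between the two OMOM groups, transmetalation to copper and syn-carbocupration of the ynoate place the ester cis to the hydroxyalkyl chain, which lactonises in the flask (cuprate conjugate addition with lactonisation).

Step 5
Reactants: 13 (6S)-6-{2-[4-(benzyloxy)phenyl]ethyl}-4-[4-methoxy-2,6-bis(methoxymethoxy)phenyl]-5,6-dihydro-2H-pyran-2-one
Product: 14 (4R,6S)-6-[2-(4-hydroxyphenyl)ethyl]-4-[4-methoxy-2,6-bis(methoxymethoxy)phenyl]oxan-2-one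
Conditions: H2 (1–3 atm), 10% Pd/C, EtOAc/EtOH, rt
Reagents that add atoms: none
Why: Heterogeneous hydrogenation should add H2 to the ring face that carries the axial C6–H, opposite the pseudo-equatorial side chain, which sets C4 cis to C6 (both equatorial), and the same catalyst removes the benzyl ether by hydrogenolysis.

Step 6
Reactants: 14 (4R,6S)-6-[2-(4-hydroxyphenyl)ethyl]-4-[4-methoxy-2,6-bis(methoxymethoxy)phenyl]oxan-2-one
Product: 15 (4R,6S)-6-{2-[4-(tert-butyldimethylsilyloxy)phenyl]ethyl}-4-[4-methoxy-2,6-bis(methoxymethoxy)phenyl]oxan-2-one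
Conditions: TBSCl, imidazole, DMF, rt
Reagents that add atoms: tert-butyldimethylsilyl chloride, CC(C)(C)[Si](C)(C)Cl
Why: Silyl ether formation at the phenol shields it from DIBAL-H, MsCl and the alane of the next three steps.

Step 7
Reactants: 15 (4R,6S)-6-{2-[4-(tert-butyldimethylsilyloxy)phenyl]ethyl}-4-[4-methoxy-2,6-bis(methoxymethoxy)phenyl]oxan-2-one
Product: 16 (4R,6S)-6-{2-[4-(tert-butyldimethylsilyloxy)phenyl]ethyl}-4-[4-methoxy-2,6-bis(methoxymethoxy)phenyl]oxan-2-ol (anomer mixture)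
Conditions: DIBAL-H (1.1 equiv), CH2Cl2, −78 °C; aq. Rochelle salt
Reagents that add atoms: none
Why: Partial reduction of a δ-lactone stops at the tetrahedral aluminium lactolate at −78 °C and gives the lactol on work-up.

Step 8
Reactants: 16 (4R,6S)-6-{2-[4-(tert-butyldimethylsilyloxy)phenyl]ethyl}-4-[4-methoxy-2,6-bis(methoxymethoxy)phenyl]oxan-2-ol
Product: 17 (2S,4R)-2-{2-[4-(tert-butyldimethylsilyloxy)phenyl]ethyl}-4-[4-methoxy-2,6-bis(methoxymethoxy)phenyl]-3,4-dihydro-2H-pyran
Conditions: MsCl, Et3N, CH2Cl2, −40 °C → reflux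
Reagents that add atoms: none
Why: Mesylation of the anomeric hydroxyl and base-induced elimination through the oxocarbenium ion give the cyclic enol ether (lactol dehydration to a glycal) without touching C4 or C6.

Step 9
Reactants: 17 (2S,4R)-2-{2-[4-(tert-butyldimethylsilyloxy)phenyl]ethyl}-4-[4-methoxy-2,6-bis(methoxymethoxy)phenyl]-3,4-dihydro-2H-pyran; 18 (4-bromophenoxy)(tert-butyl)dimethylsilane
Product: 22 (2S,3S,4S,6S)-2-[4-(tert-butyldimethylsilyloxy)phenyl]-6-{2-[4-(tert-butyldimethylsilyloxy)phenyl]ethyl}-4-[4-methoxy-2,6-bis(methoxymethoxy)phenyl]oxan-3-ol, via glycal epoxide 19 (not isolated), via aryllithium 20 (not isolated), via triarylalane 21 (not isolated)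
Conditions: (a) 17, DMDO (acetone), CH2Cl2, −78 → 0 °C, evaporation; (b) 18, n-BuLi, Et2O, −78 → 0 °C, AlCl3 (1/3 equiv), solvent exchange to CH2Cl2; (c) 19 added to 21 (2 equiv), CH2Cl2, −78 → 0 °C; aq. Rochelle salt
Reagents that add atoms: dimethyldioxirane, CC1(C)OO1
Why: Dimethyldioxirane should epoxidise the enol ether on the face anti to the allylic C4 aryl group (sets C3), and the Lewis-acidic triarylalane should open the epoxide to an oxocarbenium–aluminate ion pair that returns an aryl group to C2 from the side of the C3–O–Al bond along the axial path trans to the C6 chain (sets C2 cis to the C3 hydroxyl), as in syn-selective C-glycosylation of 1,2-anhydro sugars with organoalanes.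

Step 10
Reactants: 22 (2S,3S,4S,6S)-2-[4-(tert-butyldimethylsilyloxy)phenyl]-6-{2-[4-(tert-butyldimethylsilyloxy)phenyl]ethyl}-4-[4-methoxy-2,6-bis(methoxymethoxy)phenyl]oxan-3-ol
Product: 24 (2S,3S,4S,6S)-2-(4-acetoxyphenyl)-6-[2-(4-acetoxyphenyl)ethyl]-4-[4-methoxy-2,6-bis(methoxymethoxy)phenyl]oxan-3-yl acetate, via triol 23 (not isolated)
Conditions: TBAF (2.2 equiv), THF, 0 °C; then Ac2O, pyridine, DMAP (cat.), 0 °C → rt
Reagents that add atoms: acetic anhydride, CC(=O)OC(C)=O
Why: Fluoride desilylation followed by acetylation in the same flask converts both aryl silyl ethers and the C3 hydroxyl into acetates, which makes the C2 aryl ring electron-poor so that the benzylic C2–O1 bond should survive the two Lewis-acid steps that follow.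

Step 11
Reactants: 24 (2S,3S,4S,6S)-2-(4-acetoxyphenyl)-6-[2-(4-acetoxyphenyl)ethyl]-4-[4-methoxy-2,6-bis(methoxymethoxy)phenyl]oxan-3-yl acetate
Product: 25 (2S,3S,4S,6S)-2-(4-acetoxyphenyl)-6-[2-(4-acetoxyphenyl)ethyl]-4-(2,6-dihydroxy-4-methoxyphenyl)oxan-3-yl acetate
Conditions: ZnBr2, n-PrSH, CH2Cl2, 0 °C → rt, 10 min
Reagents that add atoms: none
Why: Lewis acid/thiol cleavage of the MOM acetals (the thiol takes the methoxymethyl group as an S,O-acetal) is fast and spares acetates, and it frees the two phenols that activate ring A.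

Step 12
Reactants: 26 (E)-3-(4-acetoxyphenyl)prop-2-enoic acid
Product: 27 (E)-3-(4-acetoxyphenyl)prop-2-enoyl chloride
Conditions: (COCl)2, DMF (cat.), CH2Cl2, 0 °C → rt; evaporation
Reagents that add atoms: oxalyl chloride, ClC(=O)C(=O)Cl
Why: Acid chloride formation by Vilsmeier-type activation does not touch the aryl acetate or the E-alkene.

Step 13
Reactants: 25 (2S,3S,4S,6S)-2-(4-acetoxyphenyl)-6-[2-(4-acetoxyphenyl)ethyl]-4-(2,6-dihydroxy-4-methoxyphenyl)oxan-3-yl acetate; 27 (E)-3-(4-acetoxyphenyl)prop-2-enoyl chloride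
Product: 28 (2S,3S,4S,6S)-2-(4-acetoxyphenyl)-6-[2-(4-acetoxyphenyl)ethyl]-4-{3-[(E)-3-(4-acetoxyphenyl)prop-2-enoyl]-2,6-dihydroxy-4-methoxyphenyl}oxan-3-yl acetate
Conditions: 27 (1.1 equiv), BF3·OEt2 (3 equiv), CH2Cl2, −20 → 20 °C; aq. NaOAc
Reagents that add atoms: none
Why: BF3 activates the acid chloride, which attacks ring A of 25 at one of its two free carbons (ortho to a free OH, ortho to OMe, para to the other OH) through a Wheland intermediate to give the aryl ketone, held as its O–BF2 chelate until work-up; any aryl ester formed by O-acylation should funnel into the same ketone by Fries shift. The closest known reaction type is the Friedel–Crafts/Fries C-acylation of phloroglucinol ethers with cinnamoyl chlorides, which gives 2'-hydroxychalcones directly. No ring is closed and no stereocenter is formed; the four oxane stereocenters are spectators. Site selectivity needs no control because rotation about the ring A–C4 bond exchanges the two reactive carbons, and the chelated carbonyl switches off the second one after the first acylation. Acylation at the carbonyl carbon must beat conjugate addition to the cinnamoyl β-carbon (dihydrocoumarin or flavanone formation), which the acetoxy group on the cinnamoyl ring, the low temperature and the BF2 chelate should secure. The benzylic C2–O1 ether must not ionise, which the acetate on the C2 aryl ring should secure.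

Step 14
Reactants: 28 (2S,3S,4S,6S)-2-(4-acetoxyphenyl)-6-[2-(4-acetoxyphenyl)ethyl]-4-{3-[(E)-3-(4-acetoxyphenyl)prop-2-enoyl]-2,6-dihydroxy-4-methoxyphenyl}oxan-3-yl acetate
Product: 29 (E)-1-{2,4-dihydroxy-3-[(2S,3S,4S,6S)-3-hydroxy-2-(4-hydroxyphenyl)-6-[2-(4-hydroxyphenyl)ethyl]oxan-4-yl]-6-methoxyphenyl}-3-(4-hydroxyphenyl)prop-2-en-1-one
Conditions: K2CO3, MeOH (degassed), 0 °C → rt; AcOH to pH 6
Reagents that add atoms: none
Why: Base-catalysed transesterification with methanol (Zemplén-type) removes the three aryl acetates and the C3 acetate under non-acidic conditions in which the hydrogen-bonded 2'-hydroxychalcone, the E-alkene and the axial C2 aryl ether should be stable, and no stereocenter is touched.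

**Compound list**
1 | 5-methoxybenzene-1,3-diol | COc1cc(O)cc(O)c1 | starting material
2 | 1-methoxy-3,5-bis(methoxymethoxy)benzene | COCOc1cc(OC)cc(OCOC)c1 | intermediate
3 | 4-(benzyloxy)benzyl chloride | ClCc1ccc(OCc2ccccc2)cc1 | starting material
4 | (S)-epichlorohydrin | ClC[C@@H]1CO1 | starting material
5 | [4-(benzyloxy)benzyl]magnesium chloride | Cl[Mg]Cc1ccc(OCc2ccccc2)cc1 | intermediate (not isolated)
6 | (S)-4-[4-(benzyloxy)phenyl]-1-chlorobutan-2-ol, formed as its chloromagnesium alkoxide | ClC[C@H](CCc1ccc(OCc2ccccc2)cc1)O | intermediate (not isolated)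
7 | (S)-2-{2-[4-(benzyloxy)phenyl]ethyl}oxirane | C1[C@H](CCc2ccc(OCc3ccccc3)cc2)O1 | intermediate
8 | ethyl propiolate | C#CC(=O)OCC | starting material
9 | ethyl 3-lithiopropiolate | [Li]C#CC(=O)OCC | intermediate (not isolated)
10 | ethyl (S)-7-[4-(benzyloxy)phenyl]-5-hydroxyhept-2-ynoate | CCOC(=O)C#CC[C@H](CCc1ccc(OCc2ccccc2)cc1)O | intermediate
11 | [4-methoxy-2,6-bis(methoxymethoxy)phenyl]lithium | [Li]c1c(OCOC)cc(OC)cc1OCOC | intermediate (not isolated)
12 | lithium bis[4-methoxy-2,6-bis(methoxymethoxy)phenyl]cuprate | [Li+].COCOc1cc(OC)cc(OCOC)c1[Cu-]c1c(OCOC)cc(OC)cc1OCOC | intermediate (not isolated)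
13 | (6S)-6-{2-[4-(benzyloxy)phenyl]ethyl}-4-[4-methoxy-2,6-bis(methoxymethoxy)phenyl]-5,6-dihydro-2H-pyran-2-one | O=C1C=C(c2c(OCOC)cc(OC)cc2OCOC)C[C@H](CCc2ccc(OCc3ccccc3)cc2)O1 | intermediate
14 | (4R,6S)-6-[2-(4-hydroxyphenyl)ethyl]-4-[4-methoxy-2,6-bis(methoxymethoxy)phenyl]oxan-2-one (4,6-cis) | COCOc1cc(OC)cc(OCOC)c1[C@@H]1C[C@H](CCc2ccc(O)cc2)OC(=O)C1 | intermediate
15 | (4R,6S)-6-{2-[4-(tert-butyldimethylsilyloxy)phenyl]ethyl}-4-[4-methoxy-2,6-bis(methoxymethoxy)phenyl]oxan-2-one | COCOc1cc(OC)cc(OCOC)c1[C@@H]1C[C@H](CCc2ccc(O[Si](C)(C)C(C)(C)C)cc2)OC(=O)C1 | intermediate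
16 | (4R,6S)-6-{2-[4-(tert-butyldimethylsilyloxy)phenyl]ethyl}-4-[4-methoxy-2,6-bis(methoxymethoxy)phenyl]oxan-2-ol (anomer mixture) | COCOc1cc(OC)cc(OCOC)c1[C@@H]1C[C@H](CCc2ccc(O[Si](C)(C)C(C)(C)C)cc2)OC(O)C1 | intermediate
17 | (2S,4R)-2-{2-[4-(tert-butyldimethylsilyloxy)phenyl]ethyl}-4-[4-methoxy-2,6-bis(methoxymethoxy)phenyl]-3,4-dihydro-2H-pyran | COCOc1cc(OC)cc(OCOC)c1[C@@H]1C[C@H](CCc2ccc(O[Si](C)(C)C(C)(C)C)cc2)OC=C1 | intermediate
18 | (4-bromophenoxy)(tert-butyl)dimethylsilane | Brc1ccc(O[Si](C)(C)C(C)(C)C)cc1 | starting material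
19 | 2,3-epoxide of 17 (1,2-anhydro form, epoxide oxygen trans to the C4 aryl group) | COCOc1cc(OC)cc(OCOC)c1[C@@H]1C[C@H](CCc2ccc(O[Si](C)(C)C(C)(C)C)cc2)O[C@@H]2[C@H]1O2 | intermediate (not isolated)
20 | [4-(tert-butyldimethylsilyloxy)phenyl]lithium | [Li]c1ccc(O[Si](C)(C)C(C)(C)C)cc1 | intermediate (not isolated)
21 | tris[4-(tert-butyldimethylsilyloxy)phenyl]aluminium | CC(C)(C)[Si](C)(C)Oc1ccc(cc1)[Al](c1ccc(O[Si](C)(C)C(C)(C)C)cc1)c1ccc(O[Si](C)(C)C(C)(C)C)cc1 | intermediate (not isolated)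
22 | (2S,3S,4S,6S)-2-[4-(tert-butyldimethylsilyloxy)phenyl]-6-{2-[4-(tert-butyldimethylsilyloxy)phenyl]ethyl}-4-[4-methoxy-2,6-bis(methoxymethoxy)phenyl]oxan-3-ol | COCOc1cc(OC)cc(OCOC)c1[C@@H]1C[C@H](CCc2ccc(O[Si](C)(C)C(C)(C)C)cc2)O[C@@H](c2ccc(O[Si](C)(C)C(C)(C)C)cc2)[C@H]1O | intermediate
23 | (2S,3S,4S,6S)-2-(4-hydroxyphenyl)-6-[2-(4-hydroxyphenyl)ethyl]-4-[4-methoxy-2,6-bis(methoxymethoxy)phenyl]oxan-3-ol, formed as its bis(tetrabutylammonium) phenoxide | COCOc1cc(OC)cc(OCOC)c1[C@@H]1C[C@H](CCc2ccc(O)cc2)O[C@@H](c2ccc(O)cc2)[C@H]1O | intermediate (not isolated)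
24 | (2S,3S,4S,6S)-2-(4-acetoxyphenyl)-6-[2-(4-acetoxyphenyl)ethyl]-4-[4-methoxy-2,6-bis(methoxymethoxy)phenyl]oxan-3-yl acetate | COCOc1cc(OC)cc(OCOC)c1[C@@H]1C[C@H](CCc2ccc(OC(C)=O)cc2)O[C@@H](c2ccc(OC(C)=O)cc2)[C@H]1OC(C)=O | intermediate
25 | (2S,3S,4S,6S)-2-(4-acetoxyphenyl)-6-[2-(4-acetoxyphenyl)ethyl]-4-(2,6-dihydroxy-4-methoxyphenyl)oxan-3-yl acetate | COc1cc(O)c([C@@H]2C[C@H](CCc3ccc(OC(C)=O)cc3)O[C@@H](c3ccc(OC(C)=O)cc3)[C@H]2OC(C)=O)c(O)c1 | intermediate
26 | (E)-3-(4-acetoxyphenyl)prop-2-enoic acid | CC(=O)Oc1ccc(/C=C/C(=O)O)cc1 | starting material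
27 | (E)-3-(4-acetoxyphenyl)prop-2-enoyl chloride | CC(=O)Oc1ccc(/C=C/C(=O)Cl)cc1 | intermediate
28 | (2S,3S,4S,6S)-2-(4-acetoxyphenyl)-6-[2-(4-acetoxyphenyl)ethyl]-4-{3-[(E)-3-(4-acetoxyphenyl)prop-2-enoyl]-2,6-dihydroxy-4-methoxyphenyl}oxan-3-yl acetate | COc1cc(O)c([C@@H]2C[C@H](CCc3ccc(OC(C)=O)cc3)O[C@@H](c3ccc(OC(C)=O)cc3)[C@H]2OC(C)=O)c(O)c1C(=O)/C=C/c1ccc(OC(C)=O)cc1 | intermediate
29 | (E)-1-{2,4-dihydroxy-3-[(2S,3S,4S,6S)-3-hydroxy-2-(4-hydroxyphenyl)-6-[2-(4-hydroxyphenyl)ethyl]oxan-4-yl]-6-methoxyphenyl}-3-(4-hydroxyphenyl)prop-2-en-1-one | COc1cc(O)c([C@@H]2C[C@H](CCc3ccc(O)cc3)O[C@@H](c3ccc(O)cc3)[C@H]2O)c(O)c1C(=O)/C=C/c1ccc(O)cc1 | target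

**Step count and risks**
Total step count: 14. Longest linear sequence: 12 steps (steps 2–11, 13, 14, from 3 and 4).

Steps most likely to fail:

1. Step 9. The aryl group may attack C2 from outside the ion pair (anti to the C3 oxygen), which would give the C2 epimer, or the epoxide may undergo a Lewis-acid-induced 1,2-hydride shift to the 3-ketone before aryl transfer. The fallback sets out from 15 and returns at 24. The potassium enolate of 15 (KHMDS, THF, −78 °C) is hydroxylated with 2-(phenylsulfonyl)-3-phenyloxaziridine anti to the C4 aryl group to the 3-hydroxy lactone F1. F1 is silylated (TBSOTf, 2,6-lutidine) to the silyl ether F2, reduced (DIBAL-H, −78 °C) to the lactol F3, and converted with benzenesulfinic acid and CaCl2 into the anomeric sulfone F4. The arylzinc bromide F5, made from aryllithium 20 and ZnBr2, should then displace the sulfone through the oxocarbenium ion along the axial path trans to the C6 chain and cis to the C3 silyloxy group, giving the tris-silyl ether F6. The conditions of step 10 (TBAF, then Ac2O) turn F6 into 24.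

2. Step 13. Ring A or its ortho hydroxyl may add to the cinnamoyl β-carbon (dihydrocoumarin or flavanone formation), O-acylation may stop short of the Fries shift, or the acylating agent may open the oxane ether. The fallback sets out from 25 and returns at 29. Ring A of 25 is C-acetylated at the same carbon (Ac2O, BF3·OEt2, then aqueous work-up; the acetyl cation has no conjugate position) to the acetophenone F7. Claisen–Schmidt condensation of F7 with 4-(allyloxy)benzaldehyde (KOH, EtOH/H2O, rt, acetates saponified in the same flask) gives the chalcone allyl ether F8. Pd(PPh3)4 and morpholine in THF remove the allyl group to give 29.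

3. Step 4. Transfer of the doubly ortho-substituted aryl group from copper may be slow, or the alkenylcopper may isomerise before protonation so that the ester ends trans to the hydroxyalkyl chain and no lactone forms. The fallback sets out from 10 and returns at 13. Pyrrolidine is added to the ynoate 10, and aqueous HCl then hydrolyses the enamine and lactonises the δ-hydroxy β-keto ester to the 4-hydroxy-5,6-dihydropyran-2-one F9. Tf2O and Et3N give the enol triflate F10. Negishi coupling (Pd2(dba)3, SPhos, THF, 50 °C) of F10 with the arylzinc chloride F11, made from aryllithium 11 and ZnCl2, gives 13.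

Further compounds
F1 | step 9 | (3S,4S,6S)-6-{2-[4-(tert-butyldimethylsilyloxy)phenyl]ethyl}-3-hydroxy-4-[4-methoxy-2,6-bis(methoxymethoxy)phenyl]oxan-2-one | COCOc1cc(OC)cc(OCOC)c1[C@@H]1C[C@H](CCc2ccc(O[Si](C)(C)C(C)(C)C)cc2)OC(=O)[C@H]1O
F2 | step 9 | 3-O-tert-butyldimethylsilyl ether of F1 | COCOc1cc(OC)cc(OCOC)c1[C@@H]1C[C@H](CCc2ccc(O[Si](C)(C)C(C)(C)C)cc2)OC(=O)[C@H]1O[Si](C)(C)C(C)(C)C
F3 | step 9 | lactol from F2 (oxan-2-ol, anomer mixture) | COCOc1cc(OC)cc(OCOC)c1[C@@H]1C[C@H](CCc2ccc(O[Si](C)(C)C(C)(C)C)cc2)OC(O)[C@H]1O[Si](C)(C)C(C)(C)C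
F4 | step 9 | 2-(phenylsulfonyl)oxane from F3 (anomer mixture) | COCOc1cc(OC)cc(OCOC)c1[C@@H]1C[C@H](CCc2ccc(O[Si](C)(C)C(C)(C)C)cc2)OC(S(=O)(=O)c2ccccc2)[C@H]1O[Si](C)(C)C(C)(C)C
F5 | step 9 | [4-(tert-butyldimethylsilyloxy)phenyl]zinc bromide | Br[Zn]c1ccc(O[Si](C)(C)C(C)(C)C)cc1
F6 | step 9 | 3-O-tert-butyldimethylsilyl ether of 22 | COCOc1cc(OC)cc(OCOC)c1[C@@H]1C[C@H](CCc2ccc(O[Si](C)(C)C(C)(C)C)cc2)O[C@@H](c2ccc(O[Si](C)(C)C(C)(C)C)cc2)[C@H]1O[Si](C)(C)C(C)(C)C
F7 | step 13 | (2S,3S,4S,6S)-4-(3-acetyl-2,6-dihydroxy-4-methoxyphenyl)-2-(4-acetoxyphenyl)-6-[2-(4-acetoxyphenyl)ethyl]oxan-3-yl acetate | COc1cc(O)c([C@@H]2C[C@H](CCc3ccc(OC(C)=O)cc3)O[C@@H](c3ccc(OC(C)=O)cc3)[C@H]2OC(C)=O)c(O)c1C(C)=O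
F8 | step 13 | 4-O-allyl ether of 29 at the cinnamoyl ring | COc1cc(O)c([C@@H]2C[C@H](CCc3ccc(O)cc3)O[C@@H](c3ccc(O)cc3)[C@H]2O)c(O)c1C(=O)/C=C/c1ccc(OCC=C)cc1
F9 | step 4 | (6S)-6-{2-[4-(benzyloxy)phenyl]ethyl}-4-hydroxy-5,6-dihydro-2H-pyran-2-one | O=C1C=C(O)C[C@H](CCc2ccc(OCc3ccccc3)cc2)O1
F10 | step 4 | (6S)-6-{2-[4-(benzyloxy)phenyl]ethyl}-2-oxo-5,6-dihydro-2H-pyran-4-yl trifluoromethanesulfonate | O=C1C=C(OS(=O)(=O)C(F)(F)F)C[C@H](CCc2ccc(OCc3ccccc3)cc2)O1
F11 | step 4 | [4-methoxy-2,6-bis(methoxymethoxy)phenyl]zinc chloride | Cl[Zn]c1c(OCOC)cc(OC)cc1OCOC
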